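**Assumption:** The target has no stereocentres, so "single enantiomer" is trivially met. The only stereocentres in the route (C2 and C3 of flavanone **10**) are transient and are destroyed in Step 6.

## Retrosynthetic overview
- The 2',5'-dihydroxy-4'-methoxy B ring is a hydroquinone. I mask it as a 2,4,5-trimethoxyphenyl group. Ceric ammonium nitrate (CAN) then oxidises only the 2',5'-OMe para pair to the 2-methoxy-p-quinone, and dithionite reduces that to the target. No selective demethylation is needed.
- The flavonol hexamethyl ether is formed by dehydrogenation of a 3-methoxyflavanone.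
- Key step: Cu-catalysed 1,4-addition of 2,4,5-trimethoxyphenylmagnesium bromide to 3,5,7-trimethoxychromone, which forms the C2–aryl bond late. This replaces the chalcone/Algar–Flynn–Oyamada and Baker–Venkataraman logic.
- 3,5,7-Trimethoxychromone comes from 1,3,5-trimethoxybenzene by Friedel–Crafts acylation with methoxyacetyl chloride and DMF-DMA annulation.
- Ring order: A ring (commercial), then C ring (Step 2), then B ring attached pre-formed (Step 5), then B-ring unmasking (Steps 7–8).

## Route

**Step 1**
Reactants: **1** 1,3,5-trimethoxybenzene; **2** methoxyacetyl chloride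
Product: **3** 1-(2-hydroxy-4,6-dimethoxyphenyl)-2-methoxyethan-1-one
Conditions: AlCl3 (3 equiv), CH2Cl2, 0 °C → rt, 6 h; aqueous HCl work-up
Reagents that add atoms: none beyond the reactants. AlCl3 leaves only H (as OH) after work-up.
Why: Friedel–Crafts acylation of the very electron-rich arene occurs at the only free ring position. The excess AlCl3 chelates the new carbonyl and removes the adjacent (ortho) methyl ether selectively, as is well known for 2,4,6-trimethoxyphenyl ketones. This gives the 2-hydroxy ketone directly, and the aliphatic OMe survives at 0 °C to rt.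

**Step 2**
Reactants: **3**; **4** N,N-dimethylformamide dimethyl acetal (DMF-DMA)
Product: **5** 3,5,7-trimethoxy-4H-chromen-4-one
Conditions: **4** (3 equiv), toluene, 110 °C, 4 h; then p-TsOH, CH2Cl2, rt
Reagents that add atoms: DMF-DMA, CN(C)C(OC)OC, which supplies the C2–H carbon.
Why: Enaminone formation on the ω-methoxy methylene (Bredereck-type condensation) gives ArCO–C(OMe)=CH–NMe2. The ortho-phenol then adds to the enaminone β-carbon and expels HNMe2 (addition–elimination), closing the pyranone with the 3-OMe already in place.

**Step 3**
Reactants: **6** 1,2,4-trimethoxybenzene; **7** N-bromosuccinimide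
Product: **8** 1-bromo-2,4,5-trimethoxybenzene
Conditions: **7** (1.05 equiv), MeCN, 0 °C → rt, 2 h
Reagents that add atoms: NBS, O=C1CCC(=O)N1Br, which supplies Br.
Why: Electrophilic bromination goes to C5. That position is para to the 2-OMe and ortho to the 4-OMe, so it is doubly activated and also the least hindered.

**Step 4**
Reactants: **8**
Product: **9** (2,4,5-trimethoxyphenyl)magnesium bromide
Conditions: Mg turnings, cat. 1,2-dibromoethane, THF, reflux, 2 h
Reagents that add atoms: Mg, [Mg], which becomes the C–MgBr bond.
Why: Standard oxidative insertion of Mg into an electron-rich aryl bromide. No acidic functional groups are present.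

**Step 5**
Reactants: **5**; **9**
Product: **10** 3,5,7-trimethoxy-2-(2,4,5-trimethoxyphenyl)chroman-4-one (3-methoxyflavanone, mixture of C2/C3 diastereomers)
Conditions: **9** (2.5 equiv), CuBr·SMe2 (20 mol%), TMSCl (3 equiv), THF, –40 → 0 °C; then 1 M HCl, rt
Reagents that add atoms: TMSCl, C[Si](C)(C)Cl, which is removed on acidic hydrolysis of the silyl enol ether, so no Si remains.
Why: Proposed new method: Cu(I)-catalysed, TMSCl-accelerated conjugate addition of an aryl Grignard to C2 of the chromone enone via an aryl-Cu(III) σ-adduct and reductive elimination, with the enolate trapped as its silyl enol ether. The closest known reaction is Cu-catalysed Grignard 1,4-addition to unsubstituted chromones and enones. It is untested on a 3,5,7-trioxygenated, deactivated chromone. The new C2 and C3 stereocentres are irrelevant because both are removed in Step 6.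

**Step 6**
Reactants: **10**
Product: **11** 3,5,7-trimethoxy-2-(2,4,5-trimethoxyphenyl)-4H-chromen-4-one
Conditions: LiHMDS (1.1 equiv), THF, –78 °C; PhSeCl (1.2 equiv); then 30% H2O2, pyridine, CH2Cl2, 0 °C → rt
Reagents that add atoms: none. PhSeCl and H2O2 leave as PhSeOH and water, and no Se remains in the product.
Why: Kinetic enolate selenation at C3, then selenoxide syn-elimination toward the benzylic C2–H (a Sharpless/Reich-type dehydrogenation) installs the C2=C3 bond. The C3 configuration is irrelevant because the selenide epimerises readily.

**Step 7**
Reactants: **11**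
Product: **12** 2-methoxy-5-(3,5,7-trimethoxy-4-oxo-4H-chromen-2-yl)cyclohexa-2,5-diene-1,4-dione
Conditions: CAN (3 equiv), MeCN/H2O 3:1, 0 °C, 15 min
Reagents that add atoms: water, O, which supplies the two quinone oxygens (the OMe carbons leave as MeOH).
Why: CAN oxidative demethylation of a 1,4-dimethoxyarene proceeds through a radical cation and gives the p-quinone. Only the 2',5'-OMe para pair can do this, because C1' carries the chromone, so the 4'-OMe is retained as the quinone OMe. The trimethoxyphenyl ring is far more oxidisable than the deactivated chromone A ring.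

**Step 8**
Reactants: **12**
Product: **13** 5-O-methyloxyayanin-A, 2',5'-dihydroxy-3,4',5,7-tetramethoxyflavone
Conditions: Na2S2O4 (5 equiv), THF/H2O 1:1, rt, 10 min, under N2
Reagents that add atoms: none. Dithionite only delivers H to the two quinone oxygens.
Why: Dithionite reduction of a p-quinone to the hydroquinone is chemoselective. The chromone C=O and the C2=C3 bond are untouched.

## Checks (completed)
- The target SMILES has a chromone with OMe at C3, C5 and C7, and a B ring with C2'-OH, C4'-OMe and C5'-OH. The route delivers exactly this pattern: Grignard C2/C4/C5 OMe become C2'/C4'/C5', and the quinone carbonyls sit at C2' and C5'.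
- Atom balance: **12** is C19H16O8, and adding 2 H gives **13**, C19H18O8, matching the target.
- The only free OH groups appear in Steps 1 and 8. The Grignard in Step 5 sees no acidic protons, because the chromone is fully O-methylated.

## Compound list
1 | 1,3,5-trimethoxybenzene | COc1cc(OC)cc(OC)c1 | starting material
2 | methoxyacetyl chloride | COCC(=O)Cl | starting material
3 | 1-(2-hydroxy-4,6-dimethoxyphenyl)-2-methoxyethanone | COCC(=O)c1c(O)cc(OC)cc1OC | intermediate
4 | DMF dimethyl acetal | CN(C)C(OC)OC | starting material (reagent)
5 | 3,5,7-trimethoxychromone | COc1cc(OC)c2c(=O)c(OC)coc2c1 | intermediate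
6 | 1,2,4-trimethoxybenzene | COc1ccc(OC)c(OC)c1 | starting material
7 | N-bromosuccinimide | O=C1CCC(=O)N1Br | starting material (reagent)
8 | 1-bromo-2,4,5-trimethoxybenzene | COc1cc(OC)c(OC)cc1Br | intermediate
9 | (2,4,5-trimethoxyphenyl)magnesium bromide | COc1cc(OC)c(OC)cc1[Mg]Br | intermediate
10 | 3,5,7-trimethoxy-2-(2,4,5-trimethoxyphenyl)chroman-4-one (diastereomer mixture) | COc1cc(OC)c2c(c1)OC(c1cc(OC)c(OC)cc1OC)C(OC)C2=O | intermediate
11 | 3,5,7-trimethoxy-2-(2,4,5-trimethoxyphenyl)chromone | COc1cc(OC)c2c(=O)c(OC)c(-c3cc(OC)c(OC)cc3OC)oc2c1 | intermediate
12 | 2-methoxy-5-(3,5,7-trimethoxychromon-2-yl)-1,4-benzoquinone | COc1cc(OC)c2c(=O)c(OC)c(C3=CC(=O)C(OC)=CC3=O)oc2c1 | intermediate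
13 | 5-O-methyloxyayanin-A (achiral) | COc1cc(OC)c2c(=O)c(OC)c(-c3cc(O)c(OC)cc3O)oc2c1 | target

## Totals
Total steps: 8. Longest linear sequence: 6 (1 → 3 → 5 → 10 → 11 → 12 → 13, in Steps 1, 2, 5, 6, 7, 8). The bromide/Grignard branch (Steps 3–4) is convergent.

## Three steps most likely to fail
1. **Step 5 (conjugate addition).** The 5,7-dimethoxy-3-methoxy chromone is a poor, hindered Michael acceptor, and 1,2-addition at C4 may compete.
   Fallback: change the strategy to an Allan–Robinson condensation of **3** with 2,4,5-trimethoxybenzoic anhydride and its sodium salt. This gives **11** directly and joins the route at Step 7.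
2. **Step 6 (dehydrogenation).** The lithium enolate of a flavanone can ring-open to the chalcone phenoxide (E1cB) before it is trapped.
   Fallback: intercept the Step 5 enolate as its TMS enol ether and do a Saegusa–Ito Pd(OAc)2/O2 oxidation, with no strong base step.
3. **Step 7 (CAN).** Over-oxidation, nitration, or attack on the A ring or C3-OMe could occur.
   Fallback: swap the B ring to a benzyl-protected partner. Use 1-bromo-2,5-bis(benzyloxy)-4-methoxybenzene in Steps 4–5, then unmask the hydroquinone by H2, Pd/C in one step, which removes Steps 7–8.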